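The side chain is cut internally, between C8' and C9' (counted outward from C2 of pyranone ring B). Because the C25 substituent is saturated, unbranched and free of functionality, that bond can be formed by crossed Kolbe electrolysis. Two carboxylic acids are decarboxylated at a platinum anode and the resulting primary radicals combine, joining an eight-carbon tether on the chromone to the heptadecyl residue of stearic acid in one operation, without creating a ring or stereocentre. The electrolysis substrate is 9-(6,8-dimethyl-4-oxochromen-2-yl)nonanoic acid with the O5 and O7 phenols of ring A masked as pivalates, built from C-methylated phloroacetophenone and a sebacic half-ester.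

Key step: step 6

Remark on the chemistry: the target is achiral, so no stereocentre has to be set. The acetophenone is acylated directly as its lithium polyanion, so no per-acylation and partial hydrolysis of the three phenols is needed.

Step 1
Reactants: 1 2,4,6-trihydroxyacetophenone
Product: 2 1-(2,4,6-trihydroxy-3,5-dimethylphenyl)ethan-1-one
Conditions: NaOMe (3 equiv), MeI (2.2 equiv), MeOH, 0 °C → reflux; then 1 M HCl
Reagents that add atoms: iodomethane, CI
Why: C-alkylation of the ambident phloroglucinol-type polyphenoxide by methyl iodide in a protic solvent, which hydrogen-bonds the oxygens and steers reaction to the two free ring carbons C3 and C5, should give the symmetrical di-C-methyl ketone, the limited charge of MeI holding back geminal over-methylation.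

Step 2
Reactants: 3 sebacic acid monomethyl ester (10-methoxy-10-oxodecanoic acid)
Product: 4 methyl 10-chloro-10-oxodecanoate
Conditions: (COCl)2 (1.3 equiv), DMF (cat.), CH2Cl2, 0 °C → rt; evaporated and used crude
Reagents that add atoms: oxalyl chloride, O=C(Cl)C(Cl)=O
Why: Acid chloride formation through the Vilsmeier-type chloroiminium species from oxalyl chloride and DMF converts only the free carboxyl group, the distal methyl ester being inert.

Step 3
Reactants: 2 1-(2,4,6-trihydroxy-3,5-dimethylphenyl)ethan-1-one; 4 methyl 10-chloro-10-oxodecanoate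
Product: 6 methyl 9-(5,7-dihydroxy-6,8-dimethyl-4-oxo-4H-chromen-2-yl)nonanoate, via aryl β-diketone 5 (not isolated)
Conditions: LiN(SiMe3)2 (5 equiv), THF, −78 → −10 °C; 4 (1.05 equiv), −78 °C → rt; 1 M HCl, extraction; crude in MeOH, conc. HCl (cat.), reflux
Reagents that add atoms: none
Why: The lithium polyanion of 2 (three phenoxides plus the ketone enolate) is acylated by the acid chloride far faster than by the methyl ester, a one-pot variant of the Baker–Venkataraman sequence, and the resulting 1,3-diketone undergoes acid-catalysed cyclodehydration through either of its two equivalent ortho-hydroxyls to close pyranone ring B, methanol as solvent keeping the ester as its methyl ester.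

Step 4
Reactants: 6 methyl 9-(5,7-dihydroxy-6,8-dimethyl-4-oxo-4H-chromen-2-yl)nonanoate
Product: 7 methyl 9-[5,7-bis(pivaloyloxy)-6,8-dimethyl-4-oxo-4H-chromen-2-yl]nonanoate
Conditions: t-BuCOCl (5 equiv), Et3N (6 equiv), DMAP (0.5 equiv), ClCH2CH2Cl, 70 °C
Reagents that add atoms: pivaloyl chloride, CC(C)(C)C(Cl)=O
Why: Nucleophilic catalysis by DMAP (O-acylation through the acylpyridinium ion) with excess acyl chloride and heat should esterify both the doubly flanked 7-OH and the chelated 5-OH, while the methyl ester and the pyranone of ring B are spectators.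

Step 5
Reactants: 7 methyl 9-[5,7-bis(pivaloyloxy)-6,8-dimethyl-4-oxo-4H-chromen-2-yl]nonanoate
Product: 8 9-[5,7-bis(pivaloyloxy)-6,8-dimethyl-4-oxo-4H-chromen-2-yl]nonanoic acid
Conditions: LiI (anhydrous, 10 equiv), EtOAc, reflux, dark; then 1 M HCl
Reagents that add atoms: none
Why: Lithium-assisted SN2 dealkylation of the unhindered methyl ester by iodide is neutral and anhydrous, so the aryl pivalates, which offer no sp3 carbon open to displacement and only a shielded carbonyl, should survive.

Step 6
Reactants: 8 9-[5,7-bis(pivaloyloxy)-6,8-dimethyl-4-oxo-4H-chromen-2-yl]nonanoic acid; 9 stearic acid (octadecanoic acid)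
Product: 10 5,7-bis(pivaloyloxy)-6,8-dimethyl-2-pentacosylchromen-4-one
Conditions: Pt anode, Pt cathode, undivided cell; 8 (1 equiv), 9 (8 equiv), KOH (ca. 5 mol % of total acid), MeOH, 45–50 °C, constant current ca. 0.25 A cm−2, stopped when 8 is consumed and while the electrolyte is still acidic
Reagents that add atoms: none
Why: Both carboxylates are discharged at the platinum anode at high current density, lose CO2 and give the primary C8' radical of the chromone tether and the heptadecyl radical, which combine in the carboxylate-rich layer at the electrode to form the C8'–C9' bond. This is a classical crossed Kolbe coupling of the kind used to extend fatty chains. No ring is closed and no stereocentre is created; attack of the C8' radical on C3 of ring B would need a ten-membered transition state and cannot compete with bimolecular coupling at the high radical density on the anode. Cross- over homo-coupling is secured statistically by the large excess of cheap stearic acid, whose symmetrical by-product is an apolar alkane removed on silica. Oxidation of carboxylate instead of the arene is secured by the two acyloxy groups and the C4 carbonyl, which make ring A electron-poor. Keeping the electrolyte weakly acidic preserves the aryl pivalates, and a platinum cathode should reduce protons in preference to the chromone.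

Step 7
Reactants: 10 5,7-bis(pivaloyloxy)-6,8-dimethyl-2-pentacosylchromen-4-one
Product: 11 5,7-dihydroxy-6,8-dimethyl-2-pentacosyl-4H-chromen-4-one
Conditions: K2CO3 (4 equiv), MeOH/THF (1:1), 40 °C; then 1 M HCl
Reagents that add atoms: none
Why: Carbonate-promoted transesterification with methanol cleaves both aryl pivalates to methyl pivalate and the diphenoxide, whose charge shields ring B from nucleophilic opening, and acidification should release the target.

Compound list
1 | 2,4,6-trihydroxyacetophenone | CC(=O)c1c(O)cc(O)cc1O | starting material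
2 | 1-(2,4,6-trihydroxy-3,5-dimethylphenyl)ethan-1-one | CC(=O)c1c(O)c(C)c(O)c(C)c1O | intermediate
3 | sebacic acid monomethyl ester (10-methoxy-10-oxodecanoic acid) | COC(=O)CCCCCCCCC(=O)O | starting material
4 | methyl 10-chloro-10-oxodecanoate | COC(=O)CCCCCCCCC(Cl)=O | intermediate
5 | methyl 10,12-dioxo-12-(2,4,6-trihydroxy-3,5-dimethylphenyl)dodecanoate (aryl β-diketone) | COC(=O)CCCCCCCCC(=O)CC(=O)c1c(O)c(C)c(O)c(C)c1O | intermediate
6 | methyl 9-(5,7-dihydroxy-6,8-dimethyl-4-oxo-4H-chromen-2-yl)nonanoate | COC(=O)CCCCCCCCc1cc(=O)c2c(O)c(C)c(O)c(C)c2o1 | intermediate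
7 | methyl 9-[5,7-bis(pivaloyloxy)-6,8-dimethyl-4-oxo-4H-chromen-2-yl]nonanoate | COC(=O)CCCCCCCCc1cc(=O)c2c(OC(=O)C(C)(C)C)c(C)c(OC(=O)C(C)(C)C)c(C)c2o1 | intermediate
8 | 9-[5,7-bis(pivaloyloxy)-6,8-dimethyl-4-oxo-4H-chromen-2-yl]nonanoic acid | OC(=O)CCCCCCCCc1cc(=O)c2c(OC(=O)C(C)(C)C)c(C)c(OC(=O)C(C)(C)C)c(C)c2o1 | intermediate
9 | stearic acid (octadecanoic acid) | CCCCCCCCCCCCCCCCCC(=O)O | starting material
10 | 5,7-bis(pivaloyloxy)-6,8-dimethyl-2-pentacosylchromen-4-one | CCCCCCCCCCCCCCCCCCCCCCCCCc1cc(=O)c2c(OC(=O)C(C)(C)C)c(C)c(OC(=O)C(C)(C)C)c(C)c2o1 | intermediate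
11 | 5,7-dihydroxy-6,8-dimethyl-2-pentacosyl-4H-chromen-4-one | CCCCCCCCCCCCCCCCCCCCCCCCCc1cc(=O)c2c(O)c(C)c(O)c(C)c2o1 | target

Total step count: 7 (steps 1–7).
Longest linear sequence: 6 steps (1, 3, 4, 5, 6, 7); step 2 is a side branch.

Steps most likely to fail

Step 6. Statistical homo-coupling of each acid, fouling of the anode by sparingly soluble long-chain products, or competing oxidation of ring A could leave little cross-product. The fallback sets out from 8 and makes the same C8'–C9' bond by nickel catalysis. Esterification of 8 with N-hydroxyphthalimide (N,N'-diisopropylcarbodiimide, DMAP cat., CH2Cl2) should give the redox-active ester 1,3-dioxoisoindolin-2-yl 9-[5,7-bis(pivaloyloxy)-6,8-dimethyl-4-oxo-4H-chromen-2-yl]nonanoate F1. Separately, 1-bromoheptadecane and Mg in THF give heptadecylmagnesium bromide F2, which ZnCl2 (0.5 equiv) converts into diheptadecylzinc F3. Decarboxylative alkyl–alkyl coupling of F1 with F3 under NiCl2(MeOCH2CH2OMe), a divalent nickel precatalyst, and 2,2'-bipyridine in THF/DMF at rt should deliver 10, where the route is rejoined.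

Step 3. Ketene formation from the enolisable acid chloride, or O-acylation without acyl transfer on the crowded polyanion, could erode formation of the diketone. The fallback sets out from 2. MOMCl (2.2 equiv) and i-Pr2NEt in CH2Cl2 should protect all but the chelated hydroxyl and give 1-[2-hydroxy-4,6-bis(methoxymethoxy)-3,5-dimethylphenyl]ethan-1-one F4. Claisen condensation of its sodium enolate (NaH, THF, reflux) with an excess of dimethyl sebacate should give methyl 12-[2-hydroxy-4,6-bis(methoxymethoxy)-3,5-dimethylphenyl]-10,12-dioxododecanoate F5. HCl in MeOH at reflux then closes ring B and strips both acetals, returning to the route at 6.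

Step 4. Acylation of the hydrogen-bonded 5-OH, wedged between the C4 carbonyl and the C6 methyl, may stop short with the bulky acyl chloride. The fallback sets out from 6 and changes the masking group to the slimmer benzoyl. BzCl, pyridine and DMAP should give methyl 9-[5,7-bis(benzoyloxy)-6,8-dimethyl-4-oxo-4H-chromen-2-yl]nonanoate F6. LiI in refluxing EtOAc should then give 9-[5,7-bis(benzoyloxy)-6,8-dimethyl-4-oxo-4H-chromen-2-yl]nonanoic acid F7. Crossed Kolbe electrolysis with 9 under the conditions of step 6 should give 5,7-bis(benzoyloxy)-6,8-dimethyl-2-pentacosylchromen-4-one F8. Methanolysis with K2CO3 in MeOH/THF returns to the route at the target 11.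

Further compounds
F1 | step 6 | 1,3-dioxoisoindolin-2-yl 9-[5,7-bis(pivaloyloxy)-6,8-dimethyl-4-oxo-4H-chromen-2-yl]nonanoate | O=C(CCCCCCCCc1cc(=O)c2c(OC(=O)C(C)(C)C)c(C)c(OC(=O)C(C)(C)C)c(C)c2o1)ON1C(=O)c2ccccc2C1=O
F2 | step 6 | heptadecylmagnesium bromide | CCCCCCCCCCCCCCCCC[Mg]Br
F3 | step 6 | diheptadecylzinc | CCCCCCCCCCCCCCCCC[Zn]CCCCCCCCCCCCCCCCC
F4 | step 3 | 1-[2-hydroxy-4,6-bis(methoxymethoxy)-3,5-dimethylphenyl]ethan-1-one | CC(=O)c1c(O)c(C)c(OCOC)c(C)c1OCOC
F5 | step 3 | methyl 12-[2-hydroxy-4,6-bis(methoxymethoxy)-3,5-dimethylphenyl]-10,12-dioxododecanoate | COC(=O)CCCCCCCCC(=O)CC(=O)c1c(O)c(C)c(OCOC)c(C)c1OCOC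
F6 | step 4 | methyl 9-[5,7-bis(benzoyloxy)-6,8-dimethyl-4-oxo-4H-chromen-2-yl]nonanoate | COC(=O)CCCCCCCCc1cc(=O)c2c(OC(=O)c3ccccc3)c(C)c(OC(=O)c3ccccc3)c(C)c2o1
F7 | step 4 | 9-[5,7-bis(benzoyloxy)-6,8-dimethyl-4-oxo-4H-chromen-2-yl]nonanoic acid | OC(=O)CCCCCCCCc1cc(=O)c2c(OC(=O)c3ccccc3)c(C)c(OC(=O)c3ccccc3)c(C)c2o1
F8 | step 4 | 5,7-bis(benzoyloxy)-6,8-dimethyl-2-pentacosylchromen-4-one | CCCCCCCCCCCCCCCCCCCCCCCCCc1cc(=O)c2c(OC(=O)c3ccccc3)c(C)c(OC(=O)c3ccccc3)c(C)c2o1
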